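**Assumption:** the target SMILES carries no stereodescriptor and the molecule has no stereocentre. The configuration of the biquinone axis is not defined, so the compound is made as drawn, without axial control.

## Retrosynthetic overview

Ring A is the quinone carrying the 2-(2-methoxyphenyl)ethyl arm; ring B is the quinone carrying the 2-phenylethyl arm.

1. The C5–C5' biquinone bond is cut in a polar sense: the ring A hydroxyquinone (electrophile at its only free position) plus the resorcinol precursor of ring B (nucleophile). One final oxidation brings both rings to the hydroxyquinone level.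
2. Each hydroxyquinone comes from a 3,5-dihydroxy-4-methylbibenzyl by Teuber oxidation, which places the third oxygen para to a phenol OH.
3. Each resorcinol ring comes from a linear C-methyl tetraketide with a dihydrocinnamoyl starter: C2→C7 aldol closure, aromatisation and loss of the C1 carboxyl as CO2 (the fold used by bibenzyl synthase), all in one flask.
4. The tetraketides come from the trianion of one common C-methyl diketo ester plus the methyl 3-arylpropanoates; the diketo ester comes from methyl 3-oxopentanoate plus an acetyl Weinreb amide.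
5. Ring order: ring A carbocycle (step 2), ring A quinone (step 3), ring B carbocycle (step 4), then the biaryl bond and ring B quinone last (step 5). The two arene rings are bought.

## Route

**Step 1**
Reactants: 1 methyl 3-oxopentanoate; 2 N-methoxy-N-methylacetamide
Product: 3 methyl 4-methyl-3,5-dioxohexanoate
Conditions: LiN(iPr)2 (2.1 equiv), THF, −78 → 0 °C; then 2, −78 → 0 °C; aq. HCl
Reagents that add atoms: none
Why: Weiler dianion γ-acylation (Claisen-type): the more nucleophilic γ-carbon of the β-keto ester dianion attacks the Weinreb amide, whose chelated tetrahedral intermediate prevents over-addition; the enolisable C4 centre is irrelevant because it becomes an sp2 ring carbon.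

**Step 2**
Reactants: 3 methyl 4-methyl-3,5-dioxohexanoate; 4 methyl 3-(2-methoxyphenyl)propanoate
Product: 8 5-[2-(2-methoxyphenyl)ethyl]-2-methylbenzene-1,3-diol, via triketo ester 5 (not isolated), via methyl resorcylate 6 (not isolated), via resorcylic acid 7 (not isolated)
Conditions: 3 (2.1 equiv), LiN(iPr)2 (6.3 equiv), THF, −78 → 0 °C; 4 (1 equiv), 0 °C → rt; aq. HCl; then KOH (to pH 9–10), MeOH/H2O, rt; KOH (6 equiv), reflux, Ar; HCl to pH 1, 70 °C
Reagents that add atoms: none
Why: Harris-type polyanion acylation at the terminal carbanion of the trianion (the second equivalent of trianion takes up the acidic product proton) gives the linear C-methyl tetraketide, whose doubly activated C2 methylene closes onto the C7 ketone at monoanion-level base (biomimetic aldol cyclisation–dehydration, not Claisen), and saponification followed by acid decarboxylation of the β-resorcylic acid gives the bibenzyl; no stereocentre is formed.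

**Step 3**
Reactants: 8 5-[2-(2-methoxyphenyl)ethyl]-2-methylbenzene-1,3-diol
Product: 9 2-hydroxy-6-[2-(2-methoxyphenyl)ethyl]-3-methylcyclohexa-2,5-diene-1,4-dione
Conditions: (KSO3)2NO (2.5 equiv), KH2PO4, H2O/acetone, 0 °C → rt
Reagents that add atoms: potassium nitrosodisulfonate (Fremy's salt), [K+].[K+].[O]N(S(=O)(=O)[O-])S(=O)(=O)[O-]
Why: Teuber oxidation: the phenol OH with a free para C–H is taken to the p-quinone by two equivalents of the nitroxyl radical while the other OH stays as the 2-hydroxy group and the 3-methyl group blocks further attack, as in the known oxidation of 2-substituted 5-alkylresorcinols to hydroxyquinones; the anisole ring is inert.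

**Step 4**
Reactants: 3 methyl 4-methyl-3,5-dioxohexanoate; 10 methyl 3-phenylpropanoate
Product: 14 2-methyl-5-(2-phenylethyl)benzene-1,3-diol, via triketo ester 11 (not isolated), via methyl resorcylate 12 (not isolated), via resorcylic acid 13 (not isolated)
Conditions: 3 (2.1 equiv), LiN(iPr)2 (6.3 equiv), THF, −78 → 0 °C; 10 (1 equiv), 0 °C → rt; aq. HCl; then KOH (to pH 9–10), MeOH/H2O, rt; KOH (6 equiv), reflux, Ar; HCl to pH 1, 70 °C
Reagents that add atoms: none
Why: the same Harris-type trianion acylation, biomimetic C2→C7 aldol aromatisation, saponification and decarboxylation as in step 2, now with the unsubstituted dihydrocinnamoyl starter; no stereocentre is formed.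

**Step 5**
Reactants: 9 2-hydroxy-6-[2-(2-methoxyphenyl)ethyl]-3-methylcyclohexa-2,5-diene-1,4-dione; 14 2-methyl-5-(2-phenylethyl)benzene-1,3-diol
Product: 16 2-hydroxy-5-[4-hydroxy-5-methyl-3,6-dioxo-2-(2-phenylethyl)cyclohexa-1,4-dien-1-yl]-6-[2-(2-methoxyphenyl)ethyl]-3-methylcyclohexa-2,5-diene-1,4-dione (target), via biaryl pentol 15 (not isolated)
Conditions: 14 (3 equiv), CF3CO2H (20 mol%), (CF3)2CHOH, rt → 40 °C, Ar; concentrate; then (KSO3)2NO (10 equiv), KH2PO4, H2O/acetone, 0 °C → rt
Reagents that add atoms: potassium nitrosodisulfonate (Fremy's salt), [K+].[K+].[O]N(S(=O)(=O)[O-])S(=O)(=O)[O-]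
Why: acid-promoted conjugate (Friedel–Crafts/Michael-type) arylation of the quinone at C5, its only unsubstituted position and β to the C1 carbonyl, by the resorcinol carbon ortho/para to its two OH groups (both such carbons are equivalent) fixes the cross-selectivity by polar roles and gives the biaryl at the hydroquinone level, and Teuber oxidation then converts the hydroquinone ring and the resorcinol ring (free para C–H) into the two hydroxyquinones, also returning any 9 reduced by redox exchange to 9; the axis forms without control, as the target defines none.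

## Compound list

1 | methyl 3-oxopentanoate | CCC(=O)CC(=O)OC | starting material
2 | N-methoxy-N-methylacetamide | CC(=O)N(C)OC | starting material
3 | methyl 4-methyl-3,5-dioxohexanoate (C4 enolisable, racemic) | COC(=O)CC(=O)C(C)C(=O)C | intermediate
4 | methyl 3-(2-methoxyphenyl)propanoate | COC(=O)CCc1ccccc1OC | starting material
5 | methyl 9-(2-methoxyphenyl)-4-methyl-3,5,7-trioxononanoate (C4 enolisable, racemic) | COC(=O)CC(=O)C(C)C(=O)CC(=O)CCc1ccccc1OC | intermediate (not isolated)
6 | methyl 2,4-dihydroxy-6-[2-(2-methoxyphenyl)ethyl]-3-methylbenzoate | COC(=O)c1c(O)c(C)c(O)cc1CCc1ccccc1OC | intermediate (not isolated)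
7 | 2,4-dihydroxy-6-[2-(2-methoxyphenyl)ethyl]-3-methylbenzoic acid | OC(=O)c1c(O)c(C)c(O)cc1CCc1ccccc1OC | intermediate (not isolated)
8 | 5-[2-(2-methoxyphenyl)ethyl]-2-methylbenzene-1,3-diol | COc1ccccc1CCc1cc(O)c(C)c(O)c1 | intermediate
9 | 2-hydroxy-6-[2-(2-methoxyphenyl)ethyl]-3-methylcyclohexa-2,5-diene-1,4-dione | COc1ccccc1CCC1=CC(=O)C(C)=C(O)C1=O | intermediate
10 | methyl 3-phenylpropanoate | COC(=O)CCc1ccccc1 | starting material
11 | methyl 4-methyl-3,5,7-trioxo-9-phenylnonanoate (C4 enolisable, racemic) | COC(=O)CC(=O)C(C)C(=O)CC(=O)CCc1ccccc1 | intermediate (not isolated)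
12 | methyl 2,4-dihydroxy-3-methyl-6-(2-phenylethyl)benzoate | COC(=O)c1c(O)c(C)c(O)cc1CCc1ccccc1 | intermediate (not isolated)
13 | 2,4-dihydroxy-3-methyl-6-(2-phenylethyl)benzoic acid | OC(=O)c1c(O)c(C)c(O)cc1CCc1ccccc1 | intermediate (not isolated)
14 | 2-methyl-5-(2-phenylethyl)benzene-1,3-diol | Cc1c(O)cc(CCc2ccccc2)cc1O | intermediate
15 | 6-[2-(2-methoxyphenyl)ethyl]-3,3'-dimethyl-6'-(2-phenylethyl)-[1,1'-biphenyl]-2,2',4,4',5-pentol | COc1ccccc1CCc1c(O)c(O)c(C)c(O)c1-c1c(O)c(C)c(O)cc1CCc1ccccc1 | intermediate (not isolated)
16 | 2-hydroxy-5-[4-hydroxy-5-methyl-3,6-dioxo-2-(2-phenylethyl)cyclohexa-1,4-dien-1-yl]-6-[2-(2-methoxyphenyl)ethyl]-3-methylcyclohexa-2,5-diene-1,4-dione | COc1ccccc1CCC1=C(C2=C(CCc3ccccc3)C(=O)C(O)=C(C)C2=O)C(=O)C(C)=C(O)C1=O | target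

## Step count and risks

Total steps: 5. Longest linear sequence: 4 (steps 1, 2, 3, 5).

**Most likely to fail, first: step 5.** The new biaryl bond is flanked by four ortho substituents, the trisubstituted hydroxyquinone is a modest electrophile, and redox exchange between 9 and the adduct can release the hydroquinone of 9, which can add to 9 and give the ring A homodimer. The excess of 14 is there to suppress this.

The fallback sets out from 8 and 14 and comes back to the route at 16; step 3 is then not needed. Equimolar 8 and 14 are coupled at the phenol stage by a one-electron oxidant (FeCl3·6H2O on SiO2, CH2Cl2, rt). The ortho/para carbons of the two phenoxyl radicals join statistically to give the two homodimers and the mixed biaryl 6-[2-(2-methoxyphenyl)ethyl]-3,3'-dimethyl-6'-(2-phenylethyl)-[1,1'-biphenyl]-2,2',4,4'-tetrol F1. F1 is the only one of the three with a single OMe group and is separated by chromatography. Both of its rings have a free C–H para to a phenol OH and are oxidised together with (KSO3)2NO (KH2PO4, H2O/acetone) to 16.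

**Second: step 2.** The enolisable ester 4 may protonate the trianion instead of acylating it, and the open triketo ester 5 can close the wrong way (Claisen closure to the acylphloroglucinol, or lactonisation).

The fallback sets out from 3 and 4 and comes back at 7. Compound 3 is lactonised (DBU, toluene, reflux) to 4-hydroxy-5,6-dimethyl-2H-pyran-2-one F2, a masked triketide. Its dianion (LiN(iPr)2, 2 equiv; OH and 6-methyl) is acylated by 4 at the 6-methyl carbon to give 4-hydroxy-6-[4-(2-methoxyphenyl)-2-oxobutyl]-5-methyl-2H-pyran-2-one F3. KOH in MeOH/H2O opens the pyrone to the triketo-acid anion. Its carboxylate cannot act as a Claisen acceptor, so it closes only by the C2→C7 aldol to 7. Acidification at 70 °C then gives 8 as in the main route.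

**Third: step 4.** This is the same cascade as step 2 and carries the same risks.

The fallback sets out from 10 and comes back at 13; it puts the carboxyl on last. The dianion of commercial 3-methylpentane-2,4-dione (CC(=O)C(C)C(=O)C; LiN(iPr)2, 2 equiv) is acylated at its terminal methyl by 10 to give 3-methyl-8-phenyloctane-2,4,6-trione F4. Its trianion (LiN(iPr)2, 3 equiv; kinetic deprotonation at the CH3 terminus) is carboxylated with CO2 to 4-methyl-3,5,7-trioxo-9-phenylnonanoic acid F5. At pH 5 the free triketo acid undergoes the aldol cyclisation spontaneously to 13, and decarboxylation gives 14.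

Either of the last two fallbacks can be used for the twin step in the other series.

## Further compounds

F1 | step 5 | 6-[2-(2-methoxyphenyl)ethyl]-3,3'-dimethyl-6'-(2-phenylethyl)-[1,1'-biphenyl]-2,2',4,4'-tetrol | COc1ccccc1CCc1cc(O)c(C)c(O)c1-c1c(O)c(C)c(O)cc1CCc1ccccc1
F2 | step 2 | 4-hydroxy-5,6-dimethyl-2H-pyran-2-one | CC1=C(C)C(O)=CC(=O)O1
F3 | step 2 | 4-hydroxy-6-[4-(2-methoxyphenyl)-2-oxobutyl]-5-methyl-2H-pyran-2-one | COc1ccccc1CCC(=O)CC1=C(C)C(O)=CC(=O)O1
F4 | step 4 | 3-methyl-8-phenyloctane-2,4,6-trione | CC(=O)C(C)C(=O)CC(=O)CCc1ccccc1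
F5 | step 4 | 4-methyl-3,5,7-trioxo-9-phenylnonanoic acid | OC(=O)CC(=O)C(C)C(=O)CC(=O)CCc1ccccc1
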